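**The question.** How much target does the north-west flask hold at 12 min, long after the last reading, and what does the rate do on the way there?

| flask | substrate | time |
|---|---|---|
| north | 100 mM |  |
| south | 200 mM |  |
| north-west | 100 mM | 12 min |

- north run (time / min: [target] / mM): 0.92: 5.3; 1.8: 14.5; 2.8: 26.0; 3.7: 30.8; 4.6: 31.8
- south run (time / min: [target] / mM): 0.92: 9.0; 1.8: 25.3; 2.8: 45.5; 3.7: 60.5; 4.6: 63.8

(standard deviation of a reading: 2 mM)

1. apparent order in [substrate] of the starting rate, round the charge of the north run (the rate where two percent of its substrate have turned into target) (one fixed amount of target, the same in the runs compared)
2. target in the north-west run at 12 min, as a share of the substrate charged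
3. which of these the readings show (the product binds the substrate / the product decays / the substrate pairs with itself)

- Overall: substrate -> target.
- Constant volume, constant temperature.
- An order is taken over about fifteen percent of the charge, up and down.

**One curve.** As fractions of the charge, the north and south runs overlay within the scatter. A pairing or binding step ties that fraction to the charge, so I take first-order steps. The fraction stalls near a third, which I read as the product decaying.

**Slowing constant.** I let the rate start in proportion to time, so the fraction starts as time squared. Pooling both runs gives 13.3% at 1.8 min and 31.9% at 4.6 min. From these I get 0.357 min⁻¹: the slowing constant, the logarithmic fall per minute of fraction over time squared. The fraction's rate is then the fraction times (2/t minus that constant).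

**The end.** From 4.6 min to 12 min, the square multiplies the fraction by 6.81 and the slowing by 0.0712. So I expect 15.4% in the north-west run.

**The start.** The same two readings give a starting time of 3.58 min: before any slowing, the fraction is the square of time over this. The north run reaches 2.00% at about 0.507 min. Putting that back into the slowing gives 0.555 min, and once more 0.560 min, at a rate of 6.43 mM min⁻¹. The same target in the south run is a fraction of 1.00%, reached at 0.358 min, then 0.382 min, then 0.384 min. Its rate is 9.71 mM min⁻¹, so across the doubling my order is 0.595.

**The result.** The forecast says 0.6, 8% and the product decays, with “the plateau is really a maximum”. The flask gives 0.62, 15.0% and the product decays.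

    substrate → intermediate (0.3540 min⁻¹)
    intermediate → target (0.4626 min⁻¹)
    target → decomposed product (0.2952 min⁻¹)

**What ran.** With 0.357 min⁻¹, I reckoned 15.4% for the north-west run against 15.0%, and 9.71 mM min⁻¹ for the south run against 9.9 mM min⁻¹. In the north-west run, substrate feeds intermediate, intermediate feeds target, and target decomposes while it is there. At 12 min, substrate stands at 1.43% of the charge, intermediate at 3.39%, target at 15.0%, and decomposed product at 80.2%.

The numbers in the tables are calculated for an exercise; scatter was added.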